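## The problem

Target 31 is a germacrane-type ester built on a single ten-membered carbocycle. The ring atoms are numbered C1 (the carbinol carbon that carries the vanillate), C2, C3 (methyl), C4, C5, C6, C7 (methyl and hydroxyl), C8, C9 and C10 (isopropyl). These labels are kept for the open-chain intermediates.

- **Ring.** The medium ring is strained and entropically hard to close. It holds an E-trisubstituted C3=C4 alkene and an E-disubstituted C8=C9 alkene in a 1,5-relationship, so heat and acid invite Cope and transannular reactions.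
- **Stereocentres.** C1 (S) and C10 (S) are neighbours and can be set together in one aldol event. C7 (R) is a fully substituted carbinol on the far side of the trans C8=C9 alkene. Neither C1 nor C10 can be relied on to control it in an open chain, so it needs reagent control or a stereospecific transfer.
- **Fragile groups.** The tertiary allylic alcohol at C7 ionises easily and must not meet acid once unveiled. The vanillate is an aryl ester with a free phenol that would not survive hydride, organolithium or alkaline peroxide, so it is attached last.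
- **Enabling feature.** C7 carries oxygen, a methyl group, the alkenyl carbon C8 and the primary carbon C6. This is the pattern left when a primary alkyl group shifts from boron onto the carbon of a lithiated secondary allylic carbamate. The C7–H of such a carbamate is acidified by the C8=C9 alkene, and C6 can carry the boron at the other end of the same chain.

## Retrosynthesis

**Ester C–O bond.** Ester 31 is cut at the acyl–oxygen bond to diol 25 and the phenol-silylated acid 28 (by way of the silyl ether 30). A secondary hydroxyl is acylated far faster than a tertiary allylic one, so no protection of C7–OH is needed. Acid 28 comes from vanillic acid 26 in one operation.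

**C7–O and C1–O unveiling.** Diol 25 comes from silyl ether 24, and 24 from the tertiary allylic boronate 23 by oxidation with retention. The oxidation must precede fluoride, because fluoride would protodeboronate a tertiary allylic boronate.

**C6–C7 and the ring (key cut).** Boronate 23 is opened at C6–C7 to the acyclic boronate carbamate 20. This is the only ring bond whose formation also creates the C7 centre with a defined configuration. A cut at C7–C8 would leave a ketone addition with no stereocontrol, and a cut at C4–C5 or C5–C6 would close the ring without creating any stereocentre. Precursor 20 is an open chain with three stereocentres, each set independently. The forward reaction must lithiate C7, capture the tethered boron at C7 and not at C9, and cyclise in preference to oligomerising.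

**C6–B and the carbamate.** Boronate 20 is traced to bromide 19 by copper-catalysed borylation, and 19 to allylic alcohol 18 by carbamoylation. Carrying a bromide instead of a boronate lets the chain pass through the peroxide work-up of the aldol step.

**C7 stereocentre and C8=C9.** Alcohol 18 comes from enone 17 by oxazaborolidine-controlled reduction, and 17 from aldehyde 16 by a Horner–Wadsworth–Emmons reaction with a β-ketophosphonate. This sets C7 by reagent control, independent of C1 and C10, and fixes the E geometry of C8=C9.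

**C1–C10.** Aldehyde 16 is traced through alcohol 15 and silyl ether 14 to aldol adduct 13. Adduct 13 is cut at C1–C10 into imide 11 and aldehyde 8. One Evans syn aldol sets both contiguous centres with known sense. Imide 11 comes from auxiliary 9 and acid chloride 10.

**C3–methyl and C4–C5.** Aldehyde 8 comes from alcohol 7, bromide 6 and mono-protected diol 5. Diol 5 is cut at C3–CH3 and C4–C5 back to alkyne 2, the silyl ether of but-3-yn-1-ol 1. Syn methylalumination fixes the E-trisubstituted alkene, and a two-carbon epoxide supplies C5–C6.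

## Roads not taken

**Alternative 1:** The cut is C9–C10. CrCl2 would turn the allylic bromide of the acyclic bromo trienal A1 into an allylchromium species that adds through C10 to the C9 aldehyde, giving cyclodecadienol A2.

- Merits: A1 is an acyclic sesquiterpene chain that needs few steps. Chromium-mediated allylation is a known way to close medium rings, and that is a real advantage over the chosen plan, whose ring closure is untested.
- Weak points: A2 has its oxygen on C9 and its alkene at C7=C8, so a 1,3-transposition must follow. That transposition runs from a trisubstituted alkene and secondary alcohol to a disubstituted alkene and tertiary alcohol, which is thermodynamically uphill, and it must deliver C7 with defined configuration in a flexible ring. The isopropenyl group must then be hydrogenated beside two ring alkenes. C1 is the only element controlling C9 and C10 in the closure.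
- Comparison: Alternative 1 is shorter and its closure is better precedented. The chosen plan sets against this that C7 is delivered directly and stereospecifically, with no oxidation-level editing on the acid-sensitive ring.

**Alternative 2:** The cut is C5–C6 with ring expansion. KH and 18-crown-6 would convert the trans-dialkenyl cyclohexanol A3 into its alkoxide. A [3,3] shift would give the ten-membered enolate, and an N-sulfonyloxaziridine would oxygenate it at C7 to give hydroxy ketone A4.

- Merits: the ring forms by expansion, with no entropic penalty, and the chair transition state reliably gives the E C3=C4 alkene. In the security of ring formation this road is better than the chosen one.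
- Weak points: the C7 configuration would rest on the facial bias of a tetrasubstituted medium-ring enolate, which cannot be predicted. The C8 ketone of A4 must then be turned into the E C8=C9 alkene by reduction and a regio- and stereodefined elimination beside a tertiary alcohol. A3 itself needs four stereocentres, two of them adjacent and fully substituted.
- Comparison: the chosen plan accepts a riskier closure in exchange for a C7 centre fixed by stereospecific transfer and a product that already has the C8=C9 alkene in place.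

**Alternative 3:** The cut is C4–C5. 9-BBN would hydroborate the vinyl group of iodo triene A5, and the alkylborane would couple with the C4 vinyl iodide under PdCl2(dppf), AsPh3 and Cs2CO3 to give the bis-silyl ether A6.

- Merits: the B-alkyl Suzuki–Miyaura reaction is a known macrocyclisation that keeps the vinyl iodide geometry. A6 is only two desilylations from diol 25, so the endgame is as short as in the chosen plan. Its precedent is closer.
- Weak points: A5 must already contain the C7 tertiary ether as a single isomer on an open chain, which needs a separate asymmetric construction of a fully substituted carbinol. The vinyl group to be hydroborated sits on that quaternary carbon. Closure through a strained palladacycle competes with β-hydride elimination and oligomerisation.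
- Comparison: the chosen plan sets against the better precedent of this closure that ring and C7 centre are made in one event from an easily made secondary carbamate.

Key step: step 15

Assumption: the lithiated carbamate is taken to be captured by the tethered boronic ester with retention at carbon, as boronic esters do in the intermolecular reaction.

## Route

Step 1
Reactants: 1 but-3-yn-1-ol
Product: 2 tert-butyl(but-3-yn-1-yloxy)dimethylsilane
Conditions: TBSCl, imidazole, DCM, 0 °C to rt
Reagents that add atoms: tert-butyldimethylsilyl chloride, CC(C)(C)[Si](C)(C)Cl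
Why: Standard silyl ether formation; it masks the oxygen that later becomes the C1 aldehyde, so that only the hydroxyl created in step 2 is turned into bromide.

Step 2
Reactants: 2 tert-butyl(but-3-yn-1-yloxy)dimethylsilane
Product: 5 (E)-6-[(tert-butyldimethylsilyl)oxy]-4-methylhex-3-en-1-ol, via alkenyldimethylalane 3 (not isolated), via lithium alkenylalanate 4 (not isolated)
Conditions: AlMe3, Cp2ZrCl2 (0.2 equiv), DCM, 0 °C to rt; solvent switch to hexane, n-BuLi, 0 °C; oxirane, THF, −30 °C to rt; aq. potassium sodium tartrate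
Reagents that add atoms: trimethylaluminium, C[Al](C)C; oxirane, C1CO1
Why: Zirconium-catalysed methylalumination (Negishi carboalumination) adds methyl and aluminium syn with methyl on the internal carbon, which fixes the E C3=C4 alkene. The derived alanate opens oxirane with retention of alkene geometry and appends C5–C6.

Step 3
Reactants: 5 (E)-6-[(tert-butyldimethylsilyl)oxy]-4-methylhex-3-en-1-ol
Product: 6 (E)-[(6-bromo-3-methylhex-3-en-1-yl)oxy](tert-butyl)dimethylsilane
Conditions: CBr4, PPh3, 2,6-lutidine, DCM, 0 °C
Reagents that add atoms: carbon tetrabromide, BrC(Br)(Br)Br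
Why: Appel bromination of a primary alcohol; the buffered, neutral conditions keep the silyl ether.

Step 4
Reactants: 6 (E)-[(6-bromo-3-methylhex-3-en-1-yl)oxy](tert-butyl)dimethylsilane
Product: 7 (E)-6-bromo-3-methylhex-3-en-1-ol
Conditions: camphorsulfonic acid (0.1 equiv), MeOH, 0 °C to rt
Reagents that add atoms: none
Why: Acid-catalysed methanolysis of a primary silyl ether; acid is used in place of fluoride so that the primary bromide is not displaced.

Step 5
Reactants: 7 (E)-6-bromo-3-methylhex-3-en-1-ol
Product: 8 (E)-6-bromo-3-methylhex-3-enal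
Conditions: Dess–Martin periodinane, NaHCO3, DCM, 0 °C to rt; crude 8 used at once
Reagents that add atoms: none
Why: Dess–Martin oxidation under buffered, base-free conditions should give the β,γ-unsaturated aldehyde without moving the alkene into conjugation.

Step 6
Reactants: 9 (R)-4-benzyloxazolidin-2-one; 10 3-methylbutanoyl chloride
Product: 11 (R)-4-benzyl-3-(3-methylbutanoyl)oxazolidin-2-one
Conditions: Et3N, DMAP (0.1 equiv), DCM, 0 °C to rt
Reagents that add atoms: none
Why: DMAP-catalysed N-acylation of the oxazolidinone with an acid chloride.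

Step 7
Reactants: 11 (R)-4-benzyl-3-(3-methylbutanoyl)oxazolidin-2-one; 8 (E)-6-bromo-3-methylhex-3-enal
Product: 13 (R)-4-benzyl-3-[(2R,3S,5E)-8-bromo-3-hydroxy-5-methyl-2-(propan-2-yl)oct-5-enoyl]oxazolidin-2-one, via dibutylboron enolate 12 (not isolated)
Conditions: Bu2BOTf, i-Pr2NEt, DCM, −78 to 0 °C; then 8, −78 to 0 °C; pH 7 buffer, MeOH, 30% H2O2, 0 °C
Reagents that add atoms: none
Why: Evans syn aldol: the Z boron enolate reacts through a closed chair transition state on the face away from the benzyl group, which sets C10 and C1 together in the configurations required by the target. The aldehyde meets a preformed enolate at −78 °C, so little free amine is left to isomerise it.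

Step 8
Reactants: 13 (R)-4-benzyl-3-[(2R,3S,5E)-8-bromo-3-hydroxy-5-methyl-2-(propan-2-yl)oct-5-enoyl]oxazolidin-2-one
Product: 14 (R)-4-benzyl-3-[(2R,3S,5E)-8-bromo-3-[(tert-butyldimethylsilyl)oxy]-5-methyl-2-(propan-2-yl)oct-5-enoyl]oxazolidin-2-one
Conditions: TBSOTf, 2,6-lutidine, DCM, −78 to 0 °C
Reagents that add atoms: tert-butyldimethylsilyl triflate, CC(C)(C)[Si](C)(C)OS(=O)(=O)C(F)(F)F
Why: Silyl triflate silylation of a hindered secondary alcohol; it blocks retro-aldol cleavage and gives a C1 protecting group that survives hydride, base and the lithium amide of step 15.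

Step 9
Reactants: 14 (R)-4-benzyl-3-[(2R,3S,5E)-8-bromo-3-[(tert-butyldimethylsilyl)oxy]-5-methyl-2-(propan-2-yl)oct-5-enoyl]oxazolidin-2-one
Product: 15 (2S,3S,5E)-8-bromo-3-[(tert-butyldimethylsilyl)oxy]-5-methyl-2-(propan-2-yl)oct-5-en-1-ol
Conditions: LiBH4, MeOH (1 equiv), THF, 0 °C
Reagents that add atoms: none
Why: Reductive cleavage of the imide at the exocyclic carbonyl releases the auxiliary; LiBH4 at 0 °C should not reduce a primary alkyl bromide.

Step 10
Reactants: 15 (2S,3S,5E)-8-bromo-3-[(tert-butyldimethylsilyl)oxy]-5-methyl-2-(propan-2-yl)oct-5-en-1-ol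
Product: 16 (2R,3S,5E)-8-bromo-3-[(tert-butyldimethylsilyl)oxy]-5-methyl-2-(propan-2-yl)oct-5-enal
Conditions: Dess–Martin periodinane, NaHCO3, DCM, 0 °C; used directly
Reagents that add atoms: none
Why: Dess–Martin oxidation; the base-free conditions should leave the epimerisable C10 centre next to the new aldehyde intact.

Step 11
Reactants: 16 (2R,3S,5E)-8-bromo-3-[(tert-butyldimethylsilyl)oxy]-5-methyl-2-(propan-2-yl)oct-5-enal
Product: 17 (3E,5S,6S,8E)-11-bromo-6-[(tert-butyldimethylsilyl)oxy]-8-methyl-5-(propan-2-yl)undeca-3,8-dien-2-one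
Conditions: (MeO)2P(O)CH2C(O)CH3, Ba(OH)2, THF/H2O (40:1), 0 °C to rt
Reagents that add atoms: dimethyl (2-oxopropyl)phosphonate, COP(=O)(CC(C)=O)OC
Why: Horner–Wadsworth–Emmons olefination with a stabilised ketophosphonate gives the E enone (C8=C9); Ba(OH)2 in wet THF is mild enough for an α-branched β-silyloxy aldehyde.

Step 12
Reactants: 17 (3E,5S,6S,8E)-11-bromo-6-[(tert-butyldimethylsilyl)oxy]-8-methyl-5-(propan-2-yl)undeca-3,8-dien-2-one
Product: 18 (2S,3E,5S,6S,8E)-11-bromo-6-[(tert-butyldimethylsilyl)oxy]-8-methyl-5-(propan-2-yl)undeca-3,8-dien-2-ol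
Conditions: (R)-2-methyl-CBS-oxazaborolidine (0.2 equiv), catecholborane, toluene, −78 °C; MeOH, then aq. NaOH wash
Reagents that add atoms: none
Why: Corey–Bakshi–Shibata reduction under reagent control: the (R)-oxazaborolidine binds the ketone with the alkenyl group as the large substituent and delivers hydride to give the (S)-carbinol at C7. Catecholborane at low temperature reduces 1,2 and leaves the alkenes alone.

Step 13
Reactants: 18 (2S,3E,5S,6S,8E)-11-bromo-6-[(tert-butyldimethylsilyl)oxy]-8-methyl-5-(propan-2-yl)undeca-3,8-dien-2-ol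
Product: 19 (2S,3E,5S,6S,8E)-11-bromo-6-[(tert-butyldimethylsilyl)oxy]-8-methyl-5-(propan-2-yl)undeca-3,8-dien-2-yl N,N-di(propan-2-yl)carbamate
Conditions: i-Pr2NC(O)Cl, Et3N, DMAP (0.1 equiv), DCM, reflux
Reagents that add atoms: N,N-diisopropylcarbamoyl chloride, CC(C)N(C(C)C)C(Cl)=O
Why: Carbamoylation of a secondary alcohol by acyl substitution, with no change at C7; the hindered carbamate is the directing and leaving group for step 15.

Step 14
Reactants: 19 (2S,3E,5S,6S,8E)-11-bromo-6-[(tert-butyldimethylsilyl)oxy]-8-methyl-5-(propan-2-yl)undeca-3,8-dien-2-yl N,N-di(propan-2-yl)carbamate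
Product: 20 (2S,3E,5S,6S,8E)-6-[(tert-butyldimethylsilyl)oxy]-8-methyl-5-(propan-2-yl)-11-(4,4,5,5-tetramethyl-1,3,2-dioxaborolan-2-yl)undeca-3,8-dien-2-yl N,N-di(propan-2-yl)carbamate
Conditions: B2pin2, CuI (0.1 equiv), PPh3 (0.13 equiv), LiOMe, DMF, rt
Reagents that add atoms: bis(pinacolato)diboron, CC1(C)OB(OC1(C)C)B1OC(C)(C)C(C)(C)O1
Why: Copper-catalysed borylation of a primary alkyl bromide with a diboron reagent, a reaction that tolerates silyl ethers, alkenes and carbamates. The dialkylcarbamate is a poor leaving group, so allylic substitution should not compete.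

Step 15
Reactants: 20 (2S,3E,5S,6S,8E)-6-[(tert-butyldimethylsilyl)oxy]-8-methyl-5-(propan-2-yl)-11-(4,4,5,5-tetramethyl-1,3,2-dioxaborolan-2-yl)undeca-3,8-dien-2-yl N,N-di(propan-2-yl)carbamate
Product: 23 tert-butyl{[(1S,3E,7S,8E,10S)-3,7-dimethyl-10-(propan-2-yl)-7-(4,4,5,5-tetramethyl-1,3,2-dioxaborolan-2-yl)cyclodeca-3,8-dien-1-yl]oxy}dimethylsilane, via lithiated carbamate 21 (not isolated), via cyclic boronate complex 22 (not isolated)
Conditions: 20 added over 6 h to lithium diisopropylamide (1.5 equiv), Et2O, −78 °C (final 2 mM); then MgBr2·OEt2, MeOH, −78 °C to rt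
Reagents that add atoms: none
Why: Proposed new method: lithium diisopropylamide, which does not add irreversibly to a pinacol boronate, removes the C7 proton (acidified by the carbamate and the C8=C9 alkene) to give 21 with lithium held on C7 by the carbamate carbonyl; the tethered C6 boronate captures C7 on the lithium-bearing face to give the eleven-membered boronate complex 22, and antiperiplanar 1,2-migration of C6 from boron to C7 expels the carbamate with inversion and forms C6–C7. The closest known reaction type is the intermolecular lithiation–borylation of secondary allylic carbamates with boronic esters, which gives tertiary allylic boronic esters stereospecifically; the ring-forming version is untested. The ten-membered carbocycle is closed by ring contraction: an eleven-membered ring is first closed through the long C7–B bond and then loses boron from the ring in the 1,2-shift, so the strained ring is not made by a direct end-to-end C–C closure. The new C7 centre is controlled only by the (S)-carbamate centre (retention, then inversion), which gives the boronate whose oxidation with retention leads to the (R)-carbinol; C1 and C10 are spectators. The step needs capture at C7 and not at C9, which the carbamate-bound lithium and the branched C10 next to C9 should secure. It also needs cyclisation in preference to oligomerisation, which slow addition at high dilution and the two E alkenes in the tether should favour. Trapping in the flask is essential because the lithiated allylic carbamate does not keep its configuration for long, and MgBr2 in methanol is added to drive the migration before the complex can revert.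

Step 16
Reactants: 23 tert-butyl{[(1S,3E,7S,8E,10S)-3,7-dimethyl-10-(propan-2-yl)-7-(4,4,5,5-tetramethyl-1,3,2-dioxaborolan-2-yl)cyclodeca-3,8-dien-1-yl]oxy}dimethylsilane
Product: 24 (1R,2E,4S,5S,7E)-5-[(tert-butyldimethylsilyl)oxy]-1,7-dimethyl-4-(propan-2-yl)cyclodeca-2,7-dien-1-ol
Conditions: 30% H2O2, 2 M NaOH, THF, 0 °C to rt
Reagents that add atoms: hydrogen peroxide, OO
Why: Alkaline peroxide oxidation of the boronic ester: hydroperoxide adds to boron and C7 migrates to oxygen with retention and without allylic shift, giving the (R)-carbinol. It is run before any fluoride step because fluoride would protodeboronate the tertiary allylic boronate.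

Step 17
Reactants: 24 (1R,2E,4S,5S,7E)-5-[(tert-butyldimethylsilyl)oxy]-1,7-dimethyl-4-(propan-2-yl)cyclodeca-2,7-dien-1-ol
Product: 25 (1R,2E,4S,5S,7E)-1,7-dimethyl-4-(propan-2-yl)cyclodeca-2,7-diene-1,5-diol
Conditions: TBAF, THF, rt to 45 °C
Reagents that add atoms: none
Why: Fluoride desilylation; the non-acidic conditions spare the tertiary allylic alcohol and the 1,5-diene.

Step 18
Reactants: 26 vanillic acid
Product: 28 4-[(tert-butyldimethylsilyl)oxy]-3-methoxybenzoic acid, via bis-silylated vanillic acid 27 (not isolated)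
Conditions: TBSCl (2.5 equiv), imidazole, DMF, rt; then AcOH/THF/H2O, rt
Reagents that add atoms: tert-butyldimethylsilyl chloride, CC(C)(C)[Si](C)(C)Cl
Why: Silylation of both acidic sites followed by selective hydrolysis of the much more labile silyl ester; mild acid leaves the aryl silyl ether in place.

Step 19
Reactants: 25 (1R,2E,4S,5S,7E)-1,7-dimethyl-4-(propan-2-yl)cyclodeca-2,7-diene-1,5-diol; 28 4-[(tert-butyldimethylsilyl)oxy]-3-methoxybenzoic acid
Product: 30 (1S,3E,7R,8E,10S)-7-hydroxy-3,7-dimethyl-10-(propan-2-yl)cyclodeca-3,8-dien-1-yl 4-[(tert-butyldimethylsilyl)oxy]-3-methoxybenzoate, via mixed anhydride 29 (not isolated)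
Conditions: 28, 2,4,6-trichlorobenzoyl chloride, Et3N, THF, rt; then 25, DMAP, toluene, rt
Reagents that add atoms: none
Why: Yamaguchi esterification: DMAP transfers the aroyl group from the mixed anhydride to the secondary C1 hydroxyl, while the tertiary C7 hydroxyl is too hindered to compete. The acyl–oxygen bond is formed, so C1 keeps its configuration.

Step 20
Reactants: 30 (1S,3E,7R,8E,10S)-7-hydroxy-3,7-dimethyl-10-(propan-2-yl)cyclodeca-3,8-dien-1-yl 4-[(tert-butyldimethylsilyl)oxy]-3-methoxybenzoate
Product: 31 (1S,3E,7R,8E,10S)-7-hydroxy-3,7-dimethyl-10-(propan-2-yl)cyclodeca-3,8-dien-1-yl 4-hydroxy-3-methoxybenzoate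
Conditions: TBAF, AcOH, THF, 0 °C
Reagents that add atoms: none
Why: Fluoride cleavage of the aryl silyl ether, which is much faster than any other reaction open to the molecule; acetic acid buffers the phenoxide so that the ester is not transesterified.

## Compound list

1 | but-3-yn-1-ol | C#CCCO | starting material
2 | tert-butyl(but-3-yn-1-yloxy)dimethylsilane | C#CCCO[Si](C)(C)C(C)(C)C | intermediate
3 | (E)-{4-[(tert-butyldimethylsilyl)oxy]-2-methylbut-1-en-1-yl}dimethylalane | C[Al](C)/C=C(\C)CCO[Si](C)(C)C(C)(C)C | intermediate (not isolated)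
4 | lithium butyl{(E)-4-[(tert-butyldimethylsilyl)oxy]-2-methylbut-1-en-1-yl}dimethylalanate | [Li+].CCCC[Al-](C)(C)/C=C(\C)CCO[Si](C)(C)C(C)(C)C | intermediate (not isolated)
5 | (E)-6-[(tert-butyldimethylsilyl)oxy]-4-methylhex-3-en-1-ol | OCC/C=C(\C)CCO[Si](C)(C)C(C)(C)C | intermediate
6 | (E)-[(6-bromo-3-methylhex-3-en-1-yl)oxy](tert-butyl)dimethylsilane | BrCC/C=C(\C)CCO[Si](C)(C)C(C)(C)C | intermediate
7 | (E)-6-bromo-3-methylhex-3-en-1-ol | BrCC/C=C(\C)CCO | intermediate
8 | (E)-6-bromo-3-methylhex-3-enal | BrCC/C=C(\C)CC=O | intermediate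
9 | (R)-4-benzyloxazolidin-2-one | O=C1N[C@H](Cc2ccccc2)CO1 | starting material
10 | 3-methylbutanoyl chloride | CC(C)CC(=O)Cl | starting material
11 | (R)-4-benzyl-3-(3-methylbutanoyl)oxazolidin-2-one | CC(C)CC(=O)N1[C@H](Cc2ccccc2)COC1=O | intermediate
12 | dibutylboron (Z)-enolate of 11 | CCCCB(CCCC)O/C(=C\C(C)C)N1[C@H](Cc2ccccc2)COC1=O | intermediate (not isolated)
13 | (R)-4-benzyl-3-[(2R,3S,5E)-8-bromo-3-hydroxy-5-methyl-2-(propan-2-yl)oct-5-enoyl]oxazolidin-2-one | BrCC/C=C(\C)C[C@H](O)[C@@H](C(C)C)C(=O)N1[C@H](Cc2ccccc2)COC1=O | intermediate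
14 | (R)-4-benzyl-3-[(2R,3S,5E)-8-bromo-3-[(tert-butyldimethylsilyl)oxy]-5-methyl-2-(propan-2-yl)oct-5-enoyl]oxazolidin-2-one | BrCC/C=C(\C)C[C@H](O[Si](C)(C)C(C)(C)C)[C@@H](C(C)C)C(=O)N1[C@H](Cc2ccccc2)COC1=O | intermediate
15 | (2S,3S,5E)-8-bromo-3-[(tert-butyldimethylsilyl)oxy]-5-methyl-2-(propan-2-yl)oct-5-en-1-ol | BrCC/C=C(\C)C[C@H](O[Si](C)(C)C(C)(C)C)[C@@H](C(C)C)CO | intermediate
16 | (2R,3S,5E)-8-bromo-3-[(tert-butyldimethylsilyl)oxy]-5-methyl-2-(propan-2-yl)oct-5-enal | BrCC/C=C(\C)C[C@H](O[Si](C)(C)C(C)(C)C)[C@@H](C(C)C)C=O | intermediate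
17 | (3E,5S,6S,8E)-11-bromo-6-[(tert-butyldimethylsilyl)oxy]-8-methyl-5-(propan-2-yl)undeca-3,8-dien-2-one | BrCC/C=C(\C)C[C@H](O[Si](C)(C)C(C)(C)C)[C@@H](C(C)C)/C=C/C(C)=O | intermediate
18 | (2S,3E,5S,6S,8E)-11-bromo-6-[(tert-butyldimethylsilyl)oxy]-8-methyl-5-(propan-2-yl)undeca-3,8-dien-2-ol | BrCC/C=C(\C)C[C@H](O[Si](C)(C)C(C)(C)C)[C@@H](C(C)C)/C=C/[C@H](C)O | intermediate
19 | (2S,3E,5S,6S,8E)-11-bromo-6-[(tert-butyldimethylsilyl)oxy]-8-methyl-5-(propan-2-yl)undeca-3,8-dien-2-yl N,N-di(propan-2-yl)carbamate | BrCC/C=C(\C)C[C@H](O[Si](C)(C)C(C)(C)C)[C@@H](C(C)C)/C=C/[C@H](C)OC(=O)N(C(C)C)C(C)C | intermediate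
20 | (2S,3E,5S,6S,8E)-6-[(tert-butyldimethylsilyl)oxy]-8-methyl-5-(propan-2-yl)-11-(4,4,5,5-tetramethyl-1,3,2-dioxaborolan-2-yl)undeca-3,8-dien-2-yl N,N-di(propan-2-yl)carbamate | CC1(C)OB(CC/C=C(\C)C[C@H](O[Si](C)(C)C(C)(C)C)[C@@H](C(C)C)/C=C/[C@H](C)OC(=O)N(C(C)C)C(C)C)OC1(C)C | intermediate
21 | 20 lithiated at the carbamate carbon (lithium in place of hydrogen, configuration retained) | CC1(C)OB(CC/C=C(\C)C[C@H](O[Si](C)(C)C(C)(C)C)[C@@H](C(C)C)/C=C/[C@]([Li])(C)OC(=O)N(C(C)C)C(C)C)OC1(C)C | intermediate (not isolated)
22 | lithium salt of the eleven-membered cyclic boronate complex (boron bonded to C6 and C7, carbamate still on C7) | [Li+].CC1(C)O[B-]2(OC1(C)C)CC/C=C(\C)C[C@H](O[Si](C)(C)C(C)(C)C)[C@@H](C(C)C)/C=C/[C@]2(C)OC(=O)N(C(C)C)C(C)C | intermediate (not isolated)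
23 | tert-butyl{[(1S,3E,7S,8E,10S)-3,7-dimethyl-10-(propan-2-yl)-7-(4,4,5,5-tetramethyl-1,3,2-dioxaborolan-2-yl)cyclodeca-3,8-dien-1-yl]oxy}dimethylsilane | CC(C)(C)[Si](C)(C)O[C@H]1C/C(C)=C/CC[C@@](C)(B2OC(C)(C)C(C)(C)O2)/C=C/[C@@H]1C(C)C | intermediate
24 | (1R,2E,4S,5S,7E)-5-[(tert-butyldimethylsilyl)oxy]-1,7-dimethyl-4-(propan-2-yl)cyclodeca-2,7-dien-1-ol | CC(C)(C)[Si](C)(C)O[C@H]1C/C(C)=C/CC[C@@](C)(O)/C=C/[C@@H]1C(C)C | intermediate
25 | (1R,2E,4S,5S,7E)-1,7-dimethyl-4-(propan-2-yl)cyclodeca-2,7-diene-1,5-diol | O[C@H]1C/C(C)=C/CC[C@@](C)(O)/C=C/[C@@H]1C(C)C | intermediate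
26 | vanillic acid (4-hydroxy-3-methoxybenzoic acid) | COc1cc(C(=O)O)ccc1O | starting material
27 | tert-butyldimethylsilyl 4-[(tert-butyldimethylsilyl)oxy]-3-methoxybenzoate | COc1cc(C(=O)O[Si](C)(C)C(C)(C)C)ccc1O[Si](C)(C)C(C)(C)C | intermediate (not isolated)
28 | 4-[(tert-butyldimethylsilyl)oxy]-3-methoxybenzoic acid | COc1cc(C(=O)O)ccc1O[Si](C)(C)C(C)(C)C | intermediate
29 | 4-[(tert-butyldimethylsilyl)oxy]-3-methoxybenzoic 2,4,6-trichlorobenzoic anhydride | COc1cc(C(=O)OC(=O)c2c(Cl)cc(Cl)cc2Cl)ccc1O[Si](C)(C)C(C)(C)C | intermediate (not isolated)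
30 | (1S,3E,7R,8E,10S)-7-hydroxy-3,7-dimethyl-10-(propan-2-yl)cyclodeca-3,8-dien-1-yl 4-[(tert-butyldimethylsilyl)oxy]-3-methoxybenzoate | COc1cc(C(=O)O[C@H]2C/C(C)=C/CC[C@@](C)(O)/C=C/[C@@H]2C(C)C)ccc1O[Si](C)(C)C(C)(C)C | intermediate
31 | (1S,3E,7R,8E,10S)-7-hydroxy-3,7-dimethyl-10-(propan-2-yl)cyclodeca-3,8-dien-1-yl 4-hydroxy-3-methoxybenzoate (CNP0162316.1) | COc1cc(C(=O)O[C@H]2C/C(C)=C/CC[C@@](C)(O)/C=C/[C@@H]2C(C)C)ccc1O | target

## Step count and least certain steps

Total: 20 steps. Longest linear sequence: 18 steps (steps 1–5, 7–17, 19 and 20).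

**Step 15 (key step).** Closure of the eleven-membered boronate complex may be slower than loss of configuration or decomposition of the lithiated carbamate. Capture by the boron of a second molecule (oligomerisation), capture at C9, or sluggish deprotonation by the amide base may also intervene. A stronger hindered base such as lithium 2,2,6,6-tetramethylpiperidide is a first adjustment.

The fallback keeps the C6–C7 bond but forms it by the known intermolecular reaction, and closes the ring at C8=C9. It sets out from 16 and returns at 24.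
- Wittig methylenation of 16 (Ph3P=CH2 from Ph3PCH3Br and KN(SiMe3)2) would give the bromo diene {[(3S,4S,6E)-9-bromo-6-methyl-3-(propan-2-yl)nona-1,6-dien-4-yl]oxy}(tert-butyl)dimethylsilane F1.
- Borylation as in step 14 would give the corresponding pinacol boronate F2.
- (S,E)-Pent-3-en-2-ol F3, from (E)-pent-3-en-2-one by the reduction of step 12, would be carbamoylated as in step 13 to (S,E)-pent-3-en-2-yl N,N-di(propan-2-yl)carbamate F4.
- Lithiation of F4 with s-BuLi and TMEDA in Et2O at −78 °C, addition of F2 and warming with MgBr2·OEt2 in MeOH would give the open-chain tertiary allylic boronate F5.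
- Oxidation as in step 16 would give the trienol (2E,4R,7E,10S,11S)-10-[(tert-butyldimethylsilyl)oxy]-4,8-dimethyl-11-(propan-2-yl)trideca-2,7,12-trien-4-ol F6.
- Ring-closing metathesis of F6 with the second-generation Grubbs catalyst in dilute toluene, with loss of propene, would give 24.

**Step 14.** The boryl-copper species may displace the allylic carbamate with allylic shift, or methoxide may eliminate HBr towards the conjugated diene, because the β-hydrogens of the homoallylic bromide are allylic. The fallback avoids copper and alkoxide. It sets out from 19 and returns at 20.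
- Finkelstein exchange (NaI, acetone) would give the iodide (2S,3E,5S,6S,8E)-6-[(tert-butyldimethylsilyl)oxy]-11-iodo-8-methyl-5-(propan-2-yl)undeca-3,8-dien-2-yl N,N-di(propan-2-yl)carbamate F7.
- Light-driven radical borylation with bis(catecholato)diboron in DMF would give the catechol boronate F8.
- Transesterification with pinacol and Et3N would give 20.

**Step 12.** Facial selectivity may be poor, because the catalyst must tell a methyl group from an alkenyl group that carries a bulky branched substituent, and conjugate reduction may compete. The fallback replaces asymmetric reduction by resolution. It sets out from 17 and returns at 18.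
- Luche reduction (NaBH4, CeCl3·7H2O, MeOH, −78 °C) would give 18 together with its C2 epimer, the (2R)-alcohol F9.
- Immobilised Candida antarctica lipase B with vinyl acetate would acetylate only the (2R)-epimer to the acetate F10, leaving 18.
- F10 would be recycled by methanolysis (K2CO3, MeOH) to F9 and MnO2 oxidation back to 17.

**Step 2.** The alanate may open oxirane incompletely, or the coordinating silyl ether may erode the regiochemistry of methylalumination. The fallback isolates a vinyl iodide and changes the nucleophile. It sets out from 2 and returns at 5.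
- The same carboalumination quenched with iodine would give (E)-tert-butyl[(4-iodo-3-methylbut-3-en-1-yl)oxy]dimethylsilane F11.
- Lithium–iodine exchange (t-BuLi, Et2O, −78 °C) and opening of oxirane in the presence of BF3·OEt2 would give 5.

## Further compounds

F1 | step 15 | {[(3S,4S,6E)-9-bromo-6-methyl-3-(propan-2-yl)nona-1,6-dien-4-yl]oxy}(tert-butyl)dimethylsilane | BrCC/C=C(\C)C[C@H](O[Si](C)(C)C(C)(C)C)[C@@H](C(C)C)C=C
F2 | step 15 | tert-butyldimethyl{[(3S,4S,6E)-6-methyl-3-(propan-2-yl)-9-(4,4,5,5-tetramethyl-1,3,2-dioxaborolan-2-yl)nona-1,6-dien-4-yl]oxy}silane | CC1(C)OB(CC/C=C(\C)C[C@H](O[Si](C)(C)C(C)(C)C)[C@@H](C(C)C)C=C)OC1(C)C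
F3 | step 15 | (S,E)-pent-3-en-2-ol | C/C=C/[C@H](C)O
F4 | step 15 | (S,E)-pent-3-en-2-yl N,N-di(propan-2-yl)carbamate | C/C=C/[C@H](C)OC(=O)N(C(C)C)C(C)C
F5 | step 15 | tert-butyldimethyl{[(3S,4S,6E,10S,11E)-6,10-dimethyl-3-(propan-2-yl)-10-(4,4,5,5-tetramethyl-1,3,2-dioxaborolan-2-yl)trideca-1,6,11-trien-4-yl]oxy}silane | C/C=C/[C@](C)(B1OC(C)(C)C(C)(C)O1)CC/C=C(\C)C[C@H](O[Si](C)(C)C(C)(C)C)[C@@H](C(C)C)C=C
F6 | step 15 | (2E,4R,7E,10S,11S)-10-[(tert-butyldimethylsilyl)oxy]-4,8-dimethyl-11-(propan-2-yl)trideca-2,7,12-trien-4-ol | C/C=C/[C@](C)(O)CC/C=C(\C)C[C@H](O[Si](C)(C)C(C)(C)C)[C@@H](C(C)C)C=C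
F7 | step 14 | (2S,3E,5S,6S,8E)-6-[(tert-butyldimethylsilyl)oxy]-11-iodo-8-methyl-5-(propan-2-yl)undeca-3,8-dien-2-yl N,N-di(propan-2-yl)carbamate | ICC/C=C(\C)C[C@H](O[Si](C)(C)C(C)(C)C)[C@@H](C(C)C)/C=C/[C@H](C)OC(=O)N(C(C)C)C(C)C
F8 | step 14 | (2S,3E,5S,6S,8E)-11-(1,3,2-benzodioxaborol-2-yl)-6-[(tert-butyldimethylsilyl)oxy]-8-methyl-5-(propan-2-yl)undeca-3,8-dien-2-yl N,N-di(propan-2-yl)carbamate | c1ccc2OB(CC/C=C(\C)C[C@H](O[Si](C)(C)C(C)(C)C)[C@@H](C(C)C)/C=C/[C@H](C)OC(=O)N(C(C)C)C(C)C)Oc2c1
F9 | step 12 | (2R,3E,5S,6S,8E)-11-bromo-6-[(tert-butyldimethylsilyl)oxy]-8-methyl-5-(propan-2-yl)undeca-3,8-dien-2-ol | BrCC/C=C(\C)C[C@H](O[Si](C)(C)C(C)(C)C)[C@@H](C(C)C)/C=C/[C@@H](C)O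
F10 | step 12 | (2R,3E,5S,6S,8E)-11-bromo-6-[(tert-butyldimethylsilyl)oxy]-8-methyl-5-(propan-2-yl)undeca-3,8-dien-2-yl acetate | BrCC/C=C(\C)C[C@H](O[Si](C)(C)C(C)(C)C)[C@@H](C(C)C)/C=C/[C@@H](C)OC(C)=O
F11 | step 2 | (E)-tert-butyl[(4-iodo-3-methylbut-3-en-1-yl)oxy]dimethylsilane | I/C=C(\C)CCO[Si](C)(C)C(C)(C)C
A1 | alternative 1 | (2E,6E,9S,10E)-12-bromo-9-[(tert-butyldimethylsilyl)oxy]-3,7,11-trimethyldodeca-2,6,10-trienal | O=C/C=C(\C)CC/C=C(\C)C[C@H](O[Si](C)(C)C(C)(C)C)/C=C(\C)CBr
A2 | alternative 1 | (1R,2E,6E,9S,10S)-9-[(tert-butyldimethylsilyl)oxy]-3,7-dimethyl-10-(prop-1-en-2-yl)cyclodeca-2,6-dien-1-ol | CC(C)(C)[Si](C)(C)O[C@H]2C/C(C)=C/CC/C(C)=C/[C@@H](O)[C@@H]2C(C)=C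
A3 | alternative 2 | (1R,2S,4S,5R)-4-[(tert-butyldimethylsilyl)oxy]-2-ethenyl-2-methyl-5-(propan-2-yl)-1-(prop-1-en-2-yl)cyclohexan-1-ol (ethenyl and propenyl groups trans) | C=C[C@]1(C)C[C@H](O[Si](C)(C)C(C)(C)C)[C@@H](C(C)C)C[C@@]1(O)C(C)=C
A4 | alternative 2 | (2R,5E,8S,9R)-8-[(tert-butyldimethylsilyl)oxy]-2-hydroxy-2,6-dimethyl-9-(propan-2-yl)cyclodec-5-en-1-one | CC(C)(C)[Si](C)(C)O[C@H]2C/C(C)=C/CC[C@@](C)(O)C(=O)C[C@@H]2C(C)C
A5 | alternative 3 | tert-butyl{[(1E,4S,5S,6E,8R)-1-iodo-2,8-dimethyl-5-(propan-2-yl)-8-[(triethylsilyl)oxy]deca-1,6,9-trien-4-yl]oxy}dimethylsilane | I/C=C(\C)C[C@H](O[Si](C)(C)C(C)(C)C)[C@@H](C(C)C)/C=C/[C@](C)(O[Si](CC)(CC)CC)C=C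
A6 | alternative 3 | tert-butyl{[(1S,3E,7R,8E,10S)-3,7-dimethyl-10-(propan-2-yl)-7-[(triethylsilyl)oxy]cyclodeca-3,8-dien-1-yl]oxy}dimethylsilane | CC(C)(C)[Si](C)(C)O[C@H]2C/C(C)=C/CC[C@@](C)(O[Si](CC)(CC)CC)/C=C/[C@@H]2C(C)C
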